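**Plan** (atom labels C1–C17 are the gibberellane numbers of the target)

- Retrosynthesis: C6–C7 is cut first, leaving a ring B ketone. Ring A (C10, C1, C2, C3, C4, C5) is fused to the furan along C2–C3 (oxygen on C3) and to ring B along C5–C10. Cutting C3–C4 and C5–C10 therefore leaves a but-2-ynoyl group (C4, C5) on C8 and a 3-vinylfuran diene (C3=C2–C1=C10) on C9.
- Earlier cuts: C5–C6 (alkynyl Grignard on a C8 aldehyde), C1=C10 (cross-metathesis with furan fragment 6), C13–C16 (ketyl–alkyne closure of ring D), C8–C15 (propargylation), C9–C10 (conjugate vinylation of a ring C enal).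
- Forward order: ketal-masked ring C enal, vinyl on C9, propargyl on C8, ring D, furan, ynone, rings A and B in one operation, then C7 and ester hydrolysis.
- Stereochemistry: C9 from a tert-leucine ester auxiliary; C8 by enolate alkylation trans to the C9 vinyl group; C13 is forced by the bridge; C6 by equilibration to the less crowded epimer.

Key step: step 16

Assumption: in step 8 the vinyl group is taken to be transferred anti to the tert-butyl group of the N,O-chelated magnesium aldimine, which with the (S)-amino ester gives the C9 configuration of the target; were the sense opposite, the (R)-amino ester would be used with nothing else changed.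

**Route**

Step 1
Reactants: 1 dimethyl furan-3,4-dicarboxylate
Product: 2 4-(methoxycarbonyl)furan-3-carboxylic acid
Conditions: KOH (1.0 equiv), MeOH, rt; then aq. HCl to pH 2
Reagents that add atoms: potassium hydroxide, [K+].[OH-]
Why: Mono-saponification of a symmetric diester (acyl substitution by hydroxide) should stop at the half-ester because the first carboxylate deactivates the molecule towards a second attack.

Step 2
Reactants: 2 4-(methoxycarbonyl)furan-3-carboxylic acid
Product: 3 methyl 4-(hydroxymethyl)furan-3-carboxylate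
Conditions: BH3·SMe2 (1.5 equiv), THF, 0 °C to rt; MeOH quench
Reagents that add atoms: none
Why: Borane reduction is chemoselective for a carboxylic acid over an ester, so only the free acid should be taken to the alcohol.

Step 3
Reactants: 3 methyl 4-(hydroxymethyl)furan-3-carboxylate
Product: 4 methyl 4-formylfuran-3-carboxylate
Conditions: MnO2 (10 equiv), CH2Cl2, rt
Reagents that add atoms: none
Why: MnO2 oxidation of a heteroaryl (benzylic-type) carbinol should stop cleanly at the aldehyde.

Step 4
Reactants: 4 methyl 4-formylfuran-3-carboxylate; 5 methyltriphenylphosphonium bromide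
Product: 6 methyl 4-ethenylfuran-3-carboxylate
Conditions: 5 (1.2 equiv), KOtBu (1.15 equiv), THF, 0 °C; then 4, 0 °C to rt
Reagents that add atoms: methyltriphenylphosphonium bromide (5), C[P+](c1ccccc1)(c1ccccc1)c1ccccc1.[Br-]
Why: Wittig methylenation, in which the unstabilised ylide should react with the aldehyde far faster than with the ester at this temperature.

Step 5
Reactants: 7 1,4-dioxaspiro[4.5]decan-7-one
Product: 9 1,4-dioxaspiro[4.5]dec-7-en-7-yl trifluoromethanesulfonate, via lithium enolate 8 (not isolated)
Conditions: LiN(SiMe3)2 (1.1 equiv), THF, −78 °C; PhNTf2 (1.1 equiv), −78 °C to rt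
Reagents that add atoms: N-phenylbis(trifluoromethanesulfonimide), O=S(=O)(N(c1ccccc1)S(=O)(=O)C(F)(F)F)C(F)(F)F
Why: Kinetic deprotonation by the hindered amide should occur at the open methylene remote from the ketal (future C9), and O-sulfonylation of that enolate gives the enol triflate with the future C8=C9 double bond.

Step 6
Reactants: 9 1,4-dioxaspiro[4.5]dec-7-en-7-yl trifluoromethanesulfonate
Product: 10 1,4-dioxaspiro[4.5]dec-7-ene-7-carbaldehyde
Conditions: Pd(PPh3)4 (5 mol%), CO (1 atm), Bu3SnH (1.1 equiv, slow addition), LiCl (3 equiv), THF, 50 °C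
Reagents that add atoms: carbon monoxide, [C-]#[O+]
Why: Palladium-catalysed formylation (reductive carbonylation) of a vinyl triflate, by oxidative addition, CO insertion and hydride transfer from the tin hydride, should give the enal whose formyl carbon is C6.

Step 7
Reactants: 10 1,4-dioxaspiro[4.5]dec-7-ene-7-carbaldehyde; 11 tert-butyl (2S)-2-amino-3,3-dimethylbutanoate
Product: 12 tert-butyl (2S)-2-[(E)-(1,4-dioxaspiro[4.5]dec-7-en-7-ylmethylidene)amino]-3,3-dimethylbutanoate
Conditions: 11 (1.0 equiv, free base from its commercial hydrochloride), 4 Å molecular sieves, benzene, 0 °C to rt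
Reagents that add atoms: tert-butyl (2S)-2-amino-3,3-dimethylbutanoate (11), CC(C)(C)[C@H](N)C(=O)OC(C)(C)C
Why: Imine condensation driven by removal of water should give the conjugated (E)-aldimine that carries the chelating ester auxiliary.

Step 8
Reactants: 12 tert-butyl (2S)-2-[(E)-(1,4-dioxaspiro[4.5]dec-7-en-7-ylmethylidene)amino]-3,3-dimethylbutanoate; 13 vinylmagnesium bromide
Product: 15 (7R,8S)-8-ethenyl-1,4-dioxaspiro[4.5]decane-7-carbaldehyde, via bromomagnesium enamide 14 (not isolated)
Conditions: CH2=CHMgBr (2.5 equiv), THF, −23 °C; then AcOH–NaOAc buffer (pH 4.5), hexane, rt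
Reagents that add atoms: vinylmagnesium bromide (13), C=C[Mg]Br; water, O
Why: Auxiliary-controlled conjugate addition of a Grignard reagent to a chelating α,β-unsaturated aldimine, in which magnesium held between the imine nitrogen and the ester carbonyl delivers the vinyl group to C9 on the face away from the tert-butyl group and so sets C9, while buffered hydrolysis releases the aldehyde (its C8 centre is re-formed in step 9) and the amino ester.

Step 9
Reactants: 15 (7R,8S)-8-ethenyl-1,4-dioxaspiro[4.5]decane-7-carbaldehyde; 16 propargyl bromide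
Product: 18 (7S,8S)-8-ethenyl-7-(prop-2-yn-1-yl)-1,4-dioxaspiro[4.5]decane-7-carbaldehyde, via potassium enolate 17 (not isolated)
Conditions: KN(SiMe3)2 (1.1 equiv), THF, −78 °C; HC≡CCH2Br (1.5 equiv), −78 to −20 °C
Reagents that add atoms: propargyl bromide (16), C#CCBr
Why: Substrate-controlled C-alkylation of an aldehyde enolate, in which the vinyl group sits equatorial and the axial trajectory is screened by the axial ketal oxygen on C13, so the electrophile should enter equatorially and place propargyl trans and the formyl carbon C6 cis to the C9 vinyl group, which sets C8.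

Step 10
Reactants: 18 (7S,8S)-8-ethenyl-7-(prop-2-yn-1-yl)-1,4-dioxaspiro[4.5]decane-7-carbaldehyde
Product: 20 (3S,4S)-4-ethenyl-3-(hydroxymethyl)-3-(prop-2-yn-1-yl)cyclohexan-1-one, via hydroxy ketal 19 (not isolated)
Conditions: NaBH4 (1.0 equiv), MeOH, 0 °C; then 2 M aq. HCl, THF, rt
Reagents that add atoms: water, O
Why: Borohydride reduction masks C6 as the neopentyl alcohol so that no aldehyde competes in the next step, and acid-catalysed ketal hydrolysis in the same flask frees the C13 ketone without risk to C8 (quaternary) or C9 (not alpha to a carbonyl).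

Step 11
Reactants: 20 (3S,4S)-4-ethenyl-3-(hydroxymethyl)-3-(prop-2-yn-1-yl)cyclohexan-1-one
Product: 21 (1S,4S,5S)-4-ethenyl-5-(hydroxymethyl)-7-methylidenebicyclo[3.2.1]octan-1-ol
Conditions: SmI2 (3 equiv), HMPA (10 equiv), t-BuOH (2 equiv), THF, 0 °C to rt
Reagents that add atoms: none
Why: SmI2-mediated ketyl–alkyne reductive cyclisation (5-exo-dig), in which the C13 ketyl adds to C16 of the axial propargyl group and the vinyl radical is reduced and protonated to the exocyclic methylene; the two-carbon bridge can span C8 and C13 on one face only, so the C13 carbinol centre is fixed by C8.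

Step 12
Reactants: 21 (1S,4S,5S)-4-ethenyl-5-(hydroxymethyl)-7-methylidenebicyclo[3.2.1]octan-1-ol; 6 methyl 4-ethenylfuran-3-carboxylate
Product: 22 methyl 4-{(E)-2-[(1S,2S,5S)-5-hydroxy-1-(hydroxymethyl)-6-methylidenebicyclo[3.2.1]octan-2-yl]ethenyl}furan-3-carboxylate
Conditions: second-generation Hoveyda–Grubbs catalyst (10 mol%), 6 (3 equiv), CH2Cl2, 40 °C
Reagents that add atoms: none
Why: Olefin cross-metathesis between the monosubstituted C9 vinyl group and the styrene-like vinylfuran should give the conjugated (E)-alkene, the 1,1-disubstituted C16 methylene being too hindered to take part and no alkyne being present at this stage.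

Step 13
Reactants: 22 methyl 4-{(E)-2-[(1S,2S,5S)-5-hydroxy-1-(hydroxymethyl)-6-methylidenebicyclo[3.2.1]octan-2-yl]ethenyl}furan-3-carboxylate
Product: 23 methyl 4-{(E)-2-[(1S,2S,5S)-1-formyl-5-hydroxy-6-methylidenebicyclo[3.2.1]octan-2-yl]ethenyl}furan-3-carboxylate
Conditions: Dess–Martin periodinane (1.3 equiv), NaHCO3, CH2Cl2, 0 °C to rt
Reagents that add atoms: none
Why: Dess–Martin oxidation converts the primary alcohol into the C6 aldehyde, and the bridgehead tertiary alcohol cannot be oxidised.

Step 14
Reactants: 23 methyl 4-{(E)-2-[(1S,2S,5S)-1-formyl-5-hydroxy-6-methylidenebicyclo[3.2.1]octan-2-yl]ethenyl}furan-3-carboxylate; 24 prop-1-ynylmagnesium bromide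
Product: 25 methyl 4-{(E)-2-[(1S,2S,5S)-5-hydroxy-1-(1-hydroxybut-2-yn-1-yl)-6-methylidenebicyclo[3.2.1]octan-2-yl]ethenyl}furan-3-carboxylate (both carbinol epimers)
Conditions: MeC≡CMgBr (3 equiv), THF, −78 to −20 °C; aq. NH4Cl
Reagents that add atoms: prop-1-ynylmagnesium bromide (24), CC#C[Mg]Br
Why: Grignard addition of an alkynyl nucleophile to the aldehyde, which at low temperature is far more electrophilic than the furan methyl ester; the new carbinol centre is removed in step 15.

Step 15
Reactants: 25 methyl 4-{(E)-2-[(1S,2S,5S)-5-hydroxy-1-(1-hydroxybut-2-yn-1-yl)-6-methylidenebicyclo[3.2.1]octan-2-yl]ethenyl}furan-3-carboxylate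
Product: 26 methyl 4-{(E)-2-[(1S,2S,5S)-1-(but-2-ynoyl)-5-hydroxy-6-methylidenebicyclo[3.2.1]octan-2-yl]ethenyl}furan-3-carboxylate
Conditions: Dess–Martin periodinane (1.5 equiv), NaHCO3, CH2Cl2, rt
Reagents that add atoms: none
Why: Dess–Martin oxidation of the secondary propargylic alcohol should give the ynone under buffered conditions that leave the tertiary alcohol and both alkenes alone.

Step 16
Reactants: 26 methyl 4-{(E)-2-[(1S,2S,5S)-1-(but-2-ynoyl)-5-hydroxy-6-methylidenebicyclo[3.2.1]octan-2-yl]ethenyl}furan-3-carboxylate
Product: 28 benzofuran-fused C6 ketone (rings A to D complete; furan methyl ester), via cyclohexadiene cycloadduct 27 (not isolated)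
Conditions: toluene (0.01 M), BHT (0.1 equiv), 130 °C, sealed tube; then rt, DDQ (1.2 equiv)
Reagents that add atoms: none
Why: On heating, the 3-vinylfuran (C10=C1 and the furan C2=C3 bond in the s-cis arrangement) should serve as the 4π partner and the ynone triple bond C5≡C4 as the 2π partner of a concerted, asynchronous intramolecular Diels–Alder reaction that forms C5–C10 and C4–C3; the closest known reactions are intramolecular cycloadditions of vinylfurans and other vinylarenes with tethered activated alkynes, followed by dehydrogenation. Ring B (C5, C6, C8, C9, C10) closes in the fused mode through the three-atom tether C9–C8–C6, and ring A (C10, C1, C2, C3, C4, C5) closes as a cyclohexa-1,4-diene in which the furan is no longer aromatic. DDQ then removes the hydrogens on C3 and C10, and rearomatisation of the furan together with formation of the benzene ring supplies the driving force. No stereocentre is created, since the sp3 carbons C3 and C10 of 27 are flattened, and C8, C9 and C13 are not touched. The selectivity needed is regiochemical: the short tether lets C5 reach C10 only, so C4 with its methyl group must bond to the furan carbon next to oxygen, the reverse orientation requiring a bridgehead double bond. The (E) geometry of C10=C1 from step 12 lets the tether fold over the diene, the neighbouring ester disfavours the unproductive s-trans rotamer, and the C6 carbonyl both activates the alkyne and ends as the ring B ketone.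

Step 17
Reactants: 28 benzofuran-fused C6 ketone (furan methyl ester); 29 (methoxymethyl)triphenylphosphonium chloride
Product: 30 C6 methoxymethylidene enol ether of 28 (E/Z mixture)
Conditions: 29 (4 equiv), KN(SiMe3)2 (3.8 equiv), THF, 0 °C; then 28, 0 to 60 °C
Reagents that add atoms: (methoxymethyl)triphenylphosphonium chloride (29), COC[P+](c1ccccc1)(c1ccccc1)c1ccccc1.[Cl-]
Why: Wittig reaction of the non-enolisable aryl ketone with (methoxymethylidene)triphenylphosphorane adds C7 as an enol ether, with excess ylide covering the free tertiary hydroxyl and the geometry of the new double bond being of no consequence.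

Step 18
Reactants: 30 C6 methoxymethylidene enol ether of 28
Product: 32 C7 aldehyde with the natural C6 configuration (furan methyl ester), via C6-epimeric aldehyde 31 (not isolated)
Conditions: 2 M aq. HCl, THF, 0 °C to rt; then DBU (0.2 equiv), CH2Cl2, rt
Reagents that add atoms: water, O
Why: Acid hydrolysis of the enol ether should protonate C6 from the more open face (that of C15 and H9) to give first the epimer with the formyl group on the ring C side, and enolisation of this α-aryl aldehyde by base then equilibrates C6 to the less crowded epimer, with C7 trans to C14 and C11 as in the target (thermodynamic control).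

Step 19
Reactants: 32 C7 aldehyde with the natural C6 configuration (furan methyl ester)
Product: 33 pharbinilic acid furan-ring methyl ester (free C7 acid)
Conditions: NaClO2, NaH2PO4, 2-methylbut-2-ene, t-BuOH/H2O, rt
Reagents that add atoms: sodium chlorite, [Na+].[O-]Cl=O
Why: Pinnick oxidation takes the aldehyde to the acid under buffered conditions that should neither touch the alkenes nor epimerise C6.

Step 20
Reactants: 33 pharbinilic acid furan-ring methyl ester
Product: 34 pharbinilic acid
Conditions: LiOH (5 equiv), THF/MeOH/H2O, rt; then aq. HCl to pH 2–3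
Reagents that add atoms: lithium hydroxide, [Li+].[OH-]
Why: Saponification of the heteroaryl methyl ester (acyl substitution by hydroxide) should leave C6 unchanged, because the C7 carboxylate is not deprotonated at carbon under these conditions.

**Compound list**

1 | dimethyl furan-3,4-dicarboxylate | COC(=O)c1cocc1C(=O)OC | starting material
2 | 4-(methoxycarbonyl)furan-3-carboxylic acid | COC(=O)c1cocc1C(=O)O | intermediate
3 | methyl 4-(hydroxymethyl)furan-3-carboxylate | COC(=O)c1cocc1CO | intermediate
4 | methyl 4-formylfuran-3-carboxylate | COC(=O)c1cocc1C=O | intermediate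
5 | methyltriphenylphosphonium bromide | C[P+](c1ccccc1)(c1ccccc1)c1ccccc1.[Br-] | starting material
6 | methyl 4-ethenylfuran-3-carboxylate | COC(=O)c1cocc1C=C | intermediate
7 | 1,4-dioxaspiro[4.5]decan-7-one | O=C1CCCC2(C1)OCCO2 | starting material
8 | lithium 1,4-dioxaspiro[4.5]dec-7-en-7-olate (not isolated) | [Li+].[O-]C1=CCCC2(C1)OCCO2 | intermediate
9 | 1,4-dioxaspiro[4.5]dec-7-en-7-yl trifluoromethanesulfonate | O=S(=O)(OC1=CCCC2(C1)OCCO2)C(F)(F)F | intermediate
10 | 1,4-dioxaspiro[4.5]dec-7-ene-7-carbaldehyde | O=CC1=CCCC2(C1)OCCO2 | intermediate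
11 | tert-butyl (2S)-2-amino-3,3-dimethylbutanoate (L-tert-leucine tert-butyl ester) | CC(C)(C)[C@H](N)C(=O)OC(C)(C)C | starting material
12 | tert-butyl (2S)-2-[(E)-(1,4-dioxaspiro[4.5]dec-7-en-7-ylmethylidene)amino]-3,3-dimethylbutanoate | CC(C)(C)[C@H](/N=C/C1=CCCC2(C1)OCCO2)C(=O)OC(C)(C)C | intermediate
13 | vinylmagnesium bromide | C=C[Mg]Br | starting material
14 | bromomagnesium enamide from vinyl addition to 12 (N cis to C9; not isolated) | C=C[C@@H]1CCC2(OCCO2)C/C1=C/N([Mg]Br)[C@H](C(=O)OC(C)(C)C)C(C)(C)C | intermediate
15 | (7R,8S)-8-ethenyl-1,4-dioxaspiro[4.5]decane-7-carbaldehyde (trans) | C=C[C@@H]1CCC2(OCCO2)C[C@H]1C=O | intermediate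
16 | propargyl bromide (3-bromoprop-1-yne) | C#CCBr | starting material
17 | potassium enolate of 15 (not isolated) | C=C[C@@H]1CCC2(OCCO2)CC1=C[O-].[K+] | intermediate
18 | (7S,8S)-8-ethenyl-7-(prop-2-yn-1-yl)-1,4-dioxaspiro[4.5]decane-7-carbaldehyde (propargyl trans to vinyl) | C=C[C@@H]1CCC2(OCCO2)C[C@]1(CC#C)C=O | intermediate
19 | [(7S,8S)-8-ethenyl-7-(prop-2-yn-1-yl)-1,4-dioxaspiro[4.5]decan-7-yl]methanol (not isolated) | C=C[C@@H]1CCC2(OCCO2)C[C@]1(CC#C)CO | intermediate
20 | (3S,4S)-4-ethenyl-3-(hydroxymethyl)-3-(prop-2-yn-1-yl)cyclohexan-1-one | C=C[C@@H]1CCC(=O)C[C@]1(CC#C)CO | intermediate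
21 | (1S,4S,5S)-4-ethenyl-5-(hydroxymethyl)-7-methylidenebicyclo[3.2.1]octan-1-ol (ring C/D diol; vinyl on C9 anti to the C15–C16 bridge) | C=C1C[C@]2(CO)C[C@@]1(O)CC[C@H]2C=C | intermediate
22 | methyl 4-{(E)-2-[(1S,2S,5S)-5-hydroxy-1-(hydroxymethyl)-6-methylidenebicyclo[3.2.1]octan-2-yl]ethenyl}furan-3-carboxylate | C=C1C[C@]2(CO)C[C@@]1(O)CC[C@H]2/C=C/c1cocc1C(=O)OC | intermediate
23 | methyl 4-{(E)-2-[(1S,2S,5S)-1-formyl-5-hydroxy-6-methylidenebicyclo[3.2.1]octan-2-yl]ethenyl}furan-3-carboxylate | C=C1C[C@]2(C=O)C[C@@]1(O)CC[C@H]2/C=C/c1cocc1C(=O)OC | intermediate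
24 | prop-1-ynylmagnesium bromide | CC#C[Mg]Br | starting material
25 | methyl 4-{(E)-2-[(1S,2S,5S)-5-hydroxy-1-(1-hydroxybut-2-yn-1-yl)-6-methylidenebicyclo[3.2.1]octan-2-yl]ethenyl}furan-3-carboxylate (carbinol epimers) | C=C1C[C@]2(C(O)C#CC)C[C@@]1(O)CC[C@H]2/C=C/c1cocc1C(=O)OC | intermediate
26 | methyl 4-{(E)-2-[(1S,2S,5S)-1-(but-2-ynoyl)-5-hydroxy-6-methylidenebicyclo[3.2.1]octan-2-yl]ethenyl}furan-3-carboxylate (C/D alcohol with butynoyl on C8 and furylvinyl on C9) | C=C1C[C@]2(C(=O)C#CC)C[C@@]1(O)CC[C@H]2/C=C/c1cocc1C(=O)OC | intermediate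
27 | cyclohexa-1,4-diene cycloadduct (C3 and C10 sp3, configuration there undefined and lost; not isolated) | C=C1C[C@]23C[C@@]1(O)CC[C@H]2C1C=C2C(C(=O)OC)=COC2C(C)=C1C3=O | intermediate
28 | benzofuran-fused C6 ketone: ring A benzofuran, ring B indanone, ring C/D unchanged, furan methyl ester | C=C1C[C@]23C[C@@]1(O)CC[C@H]2c1cc2c(C(=O)OC)coc2c(C)c1C3=O | intermediate
29 | (methoxymethyl)triphenylphosphonium chloride | COC[P+](c1ccccc1)(c1ccccc1)c1ccccc1.[Cl-] | starting material
30 | C6 methoxymethylidene enol ether of 28 (E/Z mixture) | C=C1C[C@]23C[C@@]1(O)CC[C@H]2c1cc2c(C(=O)OC)coc2c(C)c1C3=COC | intermediate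
31 | C6-epimeric C7 aldehyde (formyl cis to C14; not isolated) | C=C1C[C@]23C[C@@]1(O)CC[C@H]2c1cc2c(C(=O)OC)coc2c(C)c1[C@H]3C=O | intermediate
32 | C7 aldehyde with natural C6 configuration (formyl cis to C15), furan methyl ester | C=C1C[C@]23C[C@@]1(O)CC[C@H]2c1cc2c(C(=O)OC)coc2c(C)c1[C@@H]3C=O | intermediate
33 | pharbinilic acid furan-ring methyl ester (free C7 acid) | C=C1C[C@]23C[C@@]1(O)CC[C@H]2c1cc2c(C(=O)OC)coc2c(C)c1[C@@H]3C(=O)O | intermediate
34 | pharbinilic acid | C=C1C[C@]23C[C@@]1(O)CC[C@H]2c1cc2c(C(=O)O)coc2c(C)c1[C@@H]3C(=O)O | target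

**Step count**

Total: 20 steps (steps 1–4 make furan fragment 6; steps 5–20 are the main line).
Longest linear sequence: 16 steps (7 to 34, steps 5–20).

**Steps most likely to fail, with fallbacks**

Step 16 (key step). The cycloaddition may be too slow, because the furan C2=C3 bond must give up its aromaticity and the ester next to the vinyl group lowers the electron density of the diene; the ynone could then oligomerise before it cyclises. The fallback changes the dienophile from an alkyne to an alkene and dehydrogenates twice. Aldehyde 23 would be treated with (E)-prop-1-enylmagnesium bromide to give the allylic alcohol F1. Dess–Martin oxidation would give the (E)-but-2-enoyl ketone F2. Heating F2 in toluene should close rings A and B to the tetrahydro cycloadduct F3 (epimers at C3, C4, C5 and C10, all of which are later flattened). DDQ (2.5 equiv) in hot 1,4-dioxane would then remove four hydrogens and give 28, where the route is rejoined.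

Step 11. The ketyl may close onto the C9 vinyl group instead (5-exo-trig through a boat, giving a norbornanol), or may simply be reduced to the secondary alcohol; this is a chemoselectivity problem of the radical process. The fallback is a polar closure through an alkenylchromium species. The potassium enolate of aldehyde 15 would be alkylated with 2,3-dibromopropene to give the 2-bromoallyl aldehyde F4. NaBH4 reduction to the hydroxy ketal F5 and acid hydrolysis in the same flask would give the bromoallyl hydroxy ketone F6. An intramolecular Nozaki–Hiyama–Kishi reaction (CrCl2, catalytic NiCl2, DMF) should then add C16 to the C13 carbonyl and give diol 21.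

Step 9. Attack of the electrophile on the face syn to the vinyl group (wrong facial selectivity) would place the propargyl group cis to C10 and give the C8 epimer. The fallback lets the two C8 substituents exchange roles, so that the same facial preference is put to use. The potassium enolate of 15 would be quenched with monomeric formaldehyde to give the hydroxymethyl aldehyde F7, with CH2OH (future C6) cis to the vinyl group. Wittig reaction with (methoxymethylidene)triphenylphosphorane would give the enol ether F8. 2 M HCl would hydrolyse both enol ether and ketal to the keto aldehyde F9 (in equilibrium with its lactol). The Ohira–Bestmann reagent (K2CO3, MeOH) would convert the aldehyde into the terminal alkyne, which is hydroxy ketone 20.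

**Further compounds**

F1 | step 16 | methyl 4-{(E)-2-[(E)-1-hydroxybut-2-en-1-yl-substituted C/D alcohol]ethenyl}furan-3-carboxylate (allylic alcohol from 23, carbinol epimers) | C=C1C[C@]2(C(O)/C=C/C)C[C@@]1(O)CC[C@H]2/C=C/c1cocc1C(=O)OC
F2 | step 16 | (E)-but-2-enoyl ketone (alkene analogue of 26) | C=C1C[C@]2(C(=O)/C=C/C)C[C@@]1(O)CC[C@H]2/C=C/c1cocc1C(=O)OC
F3 | step 16 | tetrahydro cycloadduct (C3, C4, C5 and C10 sp3, epimer mixture) | C=C1C[C@]23C[C@@]1(O)CC[C@H]2C1C=C2C(C(=O)OC)=COC2C(C)C1C3=O
F4 | step 11 | (7R,8S)-7-(2-bromoprop-2-en-1-yl)-8-ethenyl-1,4-dioxaspiro[4.5]decane-7-carbaldehyde | C=C[C@@H]1CCC2(OCCO2)C[C@]1(CC(Br)=C)C=O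
F5 | step 11 | [(7R,8S)-7-(2-bromoprop-2-en-1-yl)-8-ethenyl-1,4-dioxaspiro[4.5]decan-7-yl]methanol | C=C[C@@H]1CCC2(OCCO2)C[C@]1(CC(Br)=C)CO
F6 | step 11 | (3R,4S)-3-(2-bromoprop-2-en-1-yl)-4-ethenyl-3-(hydroxymethyl)cyclohexan-1-one | C=C[C@@H]1CCC(=O)C[C@]1(CC(Br)=C)CO
F7 | step 9 | (7R,8S)-8-ethenyl-7-(hydroxymethyl)-1,4-dioxaspiro[4.5]decane-7-carbaldehyde (hydroxymethyl cis to vinyl) | C=C[C@@H]1CCC2(OCCO2)C[C@@]1(CO)C=O
F8 | step 9 | methyl enol ether from F7 (7-(2-methoxyethenyl) compound, E/Z mixture) | C=C[C@@H]1CCC2(OCCO2)C[C@@]1(CO)C=COC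
F9 | step 9 | 2-[2-ethenyl-1-(hydroxymethyl)-5-oxocyclohexyl]acetaldehyde (keto aldehyde, in equilibrium with its lactol) | C=C[C@@H]1CCC(=O)C[C@@]1(CO)CC=O
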